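1.73 /M/h is the number to carry: the late constant, the second-order rate constant with which Z and the rest (L charged, less J and Q) use each other up, read in the north-west run between 3.00 h and 15.0 h.

| flask | L | Z | remark | time |
|---|---|---|---|---|
| south-west | 0.20 M | 0.10 M | run made earlier |  |
| north-west | 0.20 M | 0.15 M | run made earlier |  |
| south | 0.10 M | 0.20 M | run made earlier |  |
| flask | 0.20 M | 0.200 M |  | 12 h |

| run | time / h | J / % | Q / % |
|---|---|---|---|
| south-west | 1.00 | 5.1 | 7.5 |
| south-west | 3.00 | 6.4 | 19.9 |
| south-west | 5.00 | 4.6 | 28.2 |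
| south-west | 8.00 | 6.7 | 35.5 |
| south-west | 12.0 | 6.8 | 39.4 |
| south-west | 15.0 | 7.5 | 42.0 |
| north-west | 1.00 | 6.4 | 9.6 |
| north-west | 2.00 | 7.2 | 18.4 |
| north-west | 3.00 | 8.1 | 26.5 |
| north-west | 5.00 | 9.4 | 38.4 |
| north-west | 8.00 | 10.2 | 49.2 |
| north-west | 15.0 | 9.5 | 58.5 |
| south | 1.33 | 10.0 | 17.8 |
| south | 4.00 | 13.0 | 44.9 |
| south | 6.00 | 13.5 | 59.0 |
| south | 10.0 | 14.3 | 73.8 |
| south | 15.0 | 15.3 | 80.4 |

(standard deviation of a reading: 0.5 percentage points)

- ratio of J to Q at 5.0 min
- ratio of J to Q at 1.0 h
- ratio of J to Q at 12 h



What does each product cost? I take it as one Z and one L: in the south-west run, J and Q together reach 0.0990 M at 15.0 h, against 0.10 M of Z charged.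

How do you get the constant? The difference between the rest and Z stays fixed, so the rate integrates: the logarithm of rest over Z climbs in a straight line, with slope the constant times that difference.

But this flask charges L and Z equally, so the difference is nil. Then the rest and Z are one amount, and its reciprocal climbs straight with slope the late constant.

Starting from what? From the charge less J. I assume J in proportion to Z charged. The north-west run, with the flask's L, averages 9.85% of J over its last two readings, which gives my estimate of 0.0263 M of J in the flask. So 0.174 M falls to 0.0377 M by 12 h, Q is 0.136 M, and the ratio is 0.193. This is a late reckoning, and I give it for 12 h, with no figure of mine for the two earlier times.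

The forecast, resting on “a fast, short-lived J route”, gives 1.7, 0.54 and 0.175 for the three times asked, and my figure for 12 h stands above its last one.

The flask gives 10.3, 0.760 and 0.193.

    L ⇌ E (K = 5.30, k = 0.00120 /s)
    L → G (k = 8.70 × 10⁻⁴ /s)
    L + Z → J (k = 8.50 × 10⁻⁴ /M/s)
    Z + G → Q (k = 5.80 × 10⁻⁴ /M/s)

At 12.0 h the flask's Z goes 130 times faster by Z + G to Q than by L + Z to J, and J stands at 12.6% at 6.00 h and 12.9% at 12.0 h, while Q climbs from 50.9% to 67.1%. Over that stretch the flask's Z, put through the same reciprocal, gives 1.89 /M/h against the late constant of 1.73 /M/h.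

For the neighbour flask, the same recipe with 0.12 M of Z, the same reckoning starts from 0.0158 M of J, and the logarithm form leaves 0.00963 M of Z by 12 h, so Q is 0.0946 M and the ratio 0.167. That neighbour computes to 7.84% of J, 47.1% of Q and a ratio of 0.166.

The readings were generated by integration on assumed constants; noise was put on by code.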